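The runs come from a simulation for an exercise; scatter was added.

Percent of the Q charged is the unit of every reading here, so a reading of E and a reading of free Q can be set side by side.

| flask | Q | remark | time |
|---|---|---|---|
| midnight | 0.25 M | run made earlier |  |
| flask | 0.50 M |  | 5.0 h |

midnight run (percent of the Q charged)

| time / min | E / % | Q / % |
|---|---|---|
| 2.50 | 3.2 | 98.0 |
| 5.00 | 1.4 | 94.3 |
| 8.00 | 4.7 | 91.4 |
| 15.0 | 6.2 | 85.3 |
| 30.0 | 12.7 | 71.8 |

(scatter of a reading: 1 percentage point)

- when, up to 5.0 h, the flask holds most E
- the amount of E, in percent of the Q charged, at that time

- a reading or a percentage of E counts all its forms, free or not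
- a reading of Q is of its free form alone

From the last midnight reading I take s = 0.450, the E gained per free Q lost, which is the selectivity, read with the scatter of its readings. If Q falls by first order at both charges, the same reading gives a rate constant k = 0.0110 min⁻¹.

Two chemists part over what s means. The first takes E as an end product, so in the flask E stays s times the free Q gone and climbs until the time allowed ends. My numbers give 43.4% there. The forecast, with its share of 0.43, prints 42% at 5 h, saying “Nothing yet shows E being consumed”.

The second, whose view I commit to, notes that in the midnight run about half of the free Q lost is missing from E, and takes E as a way station. The midnight readings give her no rate for a drain, so she guesses one with the same constant k. E then peaks at the reciprocal of k, 1.51 h, holding s times exp(-1), or 16.6%.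

The flask peaks at 2.13 h with 25.1%, and its E falls to 19.5% by 5.00 h; the peak stands later and higher than the second chemist reckoned.

    Q → Z (k = 0.00970 min⁻¹)
    Z ⇌ E (K = 4.20, k = 0.390 min⁻¹)
    Z ⇌ L (K = 2.60, k = 0.00910 min⁻¹)
    Q + E ⇌ G, settled at all times (K = 1.10 L mol⁻¹)
    Z → D (k = 0.0300 min⁻¹)
    E ⇌ J (K = 0.920, k = 0.0210 min⁻¹)

At that peak the flask holds 16.5% of J. There s times the free Q gone gives 32.3%, which is 7.2 percentage points above the E found.

The end-product view comes close before the peak. The same charge stopped at 80 min, with 43.6% of free Q, should by s hold 25.4% of E, and it holds 23.6%.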